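A direct plan would cut the C3–C1′ bond. Suzuki coupling of 3-iodochromone A1 with chromenyl boronate A2 would give bis-MOM isoflavone A3, and acid would then remove both MOM groups.
Ring A would be carried from the start as tris-MOM ether A4. Some five steps would then go into oxygen atoms and protecting groups and none into the skeleton.
The weakest step would be the iodocyclisation of enaminone A5 to A1. Two different OH groups flank the acyl carbon, both are hydrogen-bonded to it, and nothing in A5 would decide which becomes O1. A5 would also require selective cleavage of two of three MOM ethers.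
The second would be the thermal Claisen rearrangement/electrocyclisation of propargyl ether A6. Both ortho positions are free, and resorcinol ethers of this kind tend to rearrange to the carbon between the two oxygens, which would give the angular instead of the linear chromene.
The third would be the final aqueous-acid deprotection of A3, run on the most valuable material. The tertiary carbinol lies next to the 5-OH (closure to a chroman, dehydration), and the chromene and the air-sensitive hydroquinone are exposed.

**Plan of the new route**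
1. Feature used: on ring A, O5 and O8 are para, the C6 chain is a 3-hydroxy-3-methylbutyl group ortho to O5, and C8a (which bears O1) lies next to acyl-bearing C4a; this is a 2,2-dimethylchroman-6-ol opened oxidatively to its quinone, with C8a as the β-carbon of an acylquinone.
2. The retrosynthesis cuts O1–C8a and re-ties O5 to the carbinol carbon of the chain, giving open-chain α-formyl ketone 15; it then cuts C2–C3 (formylation), C3–C1′ (ketone α-arylation) and C4–C4a (directed lithiation/acylation).
3. Ring order: ring A with a sacrificial chroman ring (hydroquinone + isoprene), ring D on ring B (from a salicylaldehyde), and ring C last, in the operation that opens the chroman ring.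
4. Ring A needs only the two oxygens of hydroquinone, O1 is the enol oxygen of the C3 unit, and two free OH groups never flank the acyl carbon, so the closure has one outcome.
5. C4 of the chromene is the former CHO carbon of 7 and the only free OH is ortho to it, so only the linear chromene can form.
6. The tertiary alcohol and the hydroquinone do not exist before step 9, and the only later step is a buffered fluoride desilylation, so no acid meets them.

Key step: step 9

Assumption: the structure has no stereocentre and is achiral, so no enantiomer has to be chosen; it is built exactly as written (5,8-dihydroxy, chain at C6, 2′-OH, linear 4′,5′-fused 2,2-dimethylchromene).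

**Route**

Step 1
Reactants: 1 hydroquinone; 2 isoprene (2-methylbuta-1,3-diene)
Product: 3 2,2-dimethylchroman-6-ol
Conditions: Amberlyst-15, THF/heptane, 65 °C; 1 in excess (3 equiv)
Reagents that add atoms: none
Why: Acid-catalysed Friedel–Crafts prenylation followed by Markovnikov addition of the neighbouring OH to the prenyl alkene (chroman annulation) should give 3, since all four C–H positions of 1 are equivalent and the excess of 1 suppresses a second annulation; no stereocentre forms.

Step 2
Reactants: 3 2,2-dimethylchroman-6-ol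
Product: 4 tert-butyl[(2,2-dimethylchroman-6-yl)oxy]dimethylsilane
Conditions: TBSCl, imidazole, DMF, rt
Reagents that add atoms: TBSCl, CC(C)(C)[Si](C)(C)Cl
Why: Standard silyl ether formation; the OTBS group is a bulky, poor directing group that shields C5 and C7 in the next step and can later be removed ahead of an OTIPS group.

Step 3
Reactants: 4 tert-butyl[(2,2-dimethylchroman-6-yl)oxy]dimethylsilane
Product: 6 1-[6-(tert-butyldimethylsilyloxy)-2,2-dimethylchroman-8-yl]ethan-1-one, via aryllithium 5 (not isolated)
Conditions: s-BuLi, TMEDA, Et2O, −78 → −20 °C; MeC(O)N(OMe)Me, −78 °C → rt; aq. NH4Cl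
Reagents that add atoms: N-methoxy-N-methylacetamide, CC(=O)N(C)OC; s-BuLi, [Li]C(C)CC (lithium of 5 only)
Why: Directed ortho-metalation, in which the chroman oxygen is the only effective directing group so that lithium goes to C8, followed by Weinreb ketone synthesis, which stops at the methyl ketone.

Step 4
Reactants: 7 5-bromo-2,4-dihydroxybenzaldehyde
Product: 8 5-bromo-2-hydroxy-4-(triisopropylsilyloxy)benzaldehyde
Conditions: TIPSCl (1.05 equiv), imidazole, DMF, 0 °C → rt
Reagents that add atoms: TIPSCl, CC(C)[Si](Cl)(C(C)C)C(C)C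
Why: Selective silylation of the more acidic, non-chelated 4-OH, while the 2-OH is held in a hydrogen bond to the aldehyde and stays free.

Step 5
Reactants: 8 5-bromo-2-hydroxy-4-(triisopropylsilyloxy)benzaldehyde
Product: 11 6-bromo-2,2-dimethyl-7-(triisopropylsilyloxy)-2H-chromene, via allylic alcohol 9 (not isolated), via o-quinone methide 10 (not isolated)
Conditions: Me2C=CHMgBr (2.3 equiv), THF, 0 °C; aq. NH4Cl; crude 9, PPTS (cat.), toluene, 80 °C
Reagents that add atoms: 2-methylprop-1-enylmagnesium bromide, CC(C)=C[Mg]Br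
Why: Grignard addition (the first equivalent deprotonates the phenol), then dehydration to o-quinone methide 10 and oxa-6π electrocyclisation; the only free OH is ortho to the former CHO carbon, so only the linear chromene can form, and the racemic carbinol centre of 9 is lost again.

Step 6
Reactants: 6 1-[6-(tert-butyldimethylsilyloxy)-2,2-dimethylchroman-8-yl]ethan-1-one; 11 6-bromo-2,2-dimethyl-7-(triisopropylsilyloxy)-2H-chromene
Product: 12 1-[6-(tert-butyldimethylsilyloxy)-2,2-dimethylchroman-8-yl]-2-[2,2-dimethyl-7-(triisopropylsilyloxy)-2H-chromen-6-yl]ethan-1-one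
Conditions: Pd2(dba)3 (cat.), XPhos (cat.), K3PO4, toluene, 90 °C
Reagents that add atoms: none
Why: Palladium-catalysed α-arylation of a methyl ketone (Buchwald–Hartwig type); the weak base K3PO4 should spare both aryl silyl ethers and the hindered monoaryl ketone should resist a second arylation.

Step 7
Reactants: 12 the deoxybenzoin from step 6
Product: 14 (Z)-1-[6-(tert-butyldimethylsilyloxy)-2,2-dimethylchroman-8-yl]-2-[2,2-dimethyl-7-(triisopropylsilyloxy)-2H-chromen-6-yl]-3-hydroxyprop-2-en-1-one, via lithium enolate 13 (not isolated)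
Conditions: LiHMDS, THF, −78 °C; HCO2CH2CF3, −78 → 0 °C; 1 M HCl
Reagents that add atoms: 2,2,2-trifluoroethyl formate, O=COCC(F)(F)F; LiHMDS, [Li]N([Si](C)(C)C)[Si](C)(C)C (lithium of 13 only)
Why: Claisen-type C-formylation of the lithium enolate; the weakly nucleophilic trifluoroethoxide leaves the silyl ethers alone, and with no OH ortho to the acyl carbon the β-ketoaldehyde stays open as its chelated (Z)-enol.

Step 8
Reactants: 14 the bis-silylated formyl ketone (enol)
Product: 15 (Z)-2-[2,2-dimethyl-7-(triisopropylsilyloxy)-2H-chromen-6-yl]-3-hydroxy-1-(6-hydroxy-2,2-dimethylchroman-8-yl)prop-2-en-1-one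
Conditions: TBAF (1.0 equiv), AcOH (1.0 equiv), THF, −20 °C
Reagents that add atoms: none
Why: Fluoride desilylation under kinetic control; the unhindered aryl OTBS group should be cleaved much faster than the OTIPS group, which is also flanked by the C3 substituent, and AcOH buffers phenoxide and enolate.

Step 9
Reactants: 15 the chromanol-enol from step 8
Product: 19 3-[2,2-dimethyl-7-(triisopropylsilyloxy)-2H-chromen-6-yl]-5,8-dihydroxy-6-(3-hydroxy-3-methylbutyl)-4H-chromen-4-one, via hemiketal 16 (not isolated), via acylquinone 17 (not isolated), via isoflavonequinone 18 (not isolated)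
Conditions: 15 added to PhI(OAc)2 (2.2 equiv), MeCN/H2O 4:1, 0 °C, Ar; then aq. Na2S2O4, EtOAc, rt
Reagents that add atoms: water, O
Why: Proposed new method: PhI(OAc)2 exchanges a ligand with the only free phenol (para to the chroman oxygen), two-electron oxidation gives the oxygen-stabilised aryloxenium ion, water adds at the carbon that bears the chroman oxygen, and hemiketal 16 collapses to acylquinone 17, which releases the tertiary alcohol of the chain and turns C5 into a carbonyl, as a tocopherol goes to its tocopherylquinone. In 17 the carbon C8a is β to both C5=O and the C4 ketone, so the enol oxygen should add there in a 6-endo-trig oxa-Michael closure of ring C (equally describable as an oxa-6π closure), and tautomerisation re-aromatises ring A to the 5,8-hydroquinone. This hydroquinone is oxidised more easily than 15, so a second equivalent of oxidant is budgeted to carry all material to quinone 18 and dithionite returns 19 in the same flask; direct attack of the enol on the aryloxenium ion ortho to the phenol oxygen would also end in 18 after the second oxidation. The closest known reaction types are the oxidation of p-alkoxyphenols and 6-chromanols to quinones with hypervalent iodine or Fe(III), and the closure of xanthone-1,4-quinones by addition of a pendant phenol to an aroylquinone made in situ; using an enol oxygen to build a chromone is the new element. No stereocentre remains, since the racemic hemiketal carbon of 16 is lost on ring opening. The step needs C8a–O rather than C5–O bond formation and attack at one phenol only: C5 is first an ether carbon and then a carbonyl whose 1,2-adduct forms reversibly and cannot aromatise, C8a is the only conjugate position within reach of a six-membered ring, the B-ring phenol is silylated, and the chromene alkene is inert to unactivated PhI(OAc)2.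

Step 10
Reactants: 19 the 2′-O-TIPS ether of the target
Product: 20 target
Conditions: TBAF, AcOH (1:1), THF, 0 °C → rt, Ar, degassed solvents
Reagents that add atoms: none
Why: Buffered fluoride cleavage of the aryl TIPS ether under nearly neutral conditions, to which the tertiary alcohol, the chromene, the chromone and (under argon) the hydroquinone should be inert; no stereocentre is involved.

**Compound list**
1 | hydroquinone | Oc1ccc(O)cc1 | starting material
2 | isoprene | C=CC(C)=C | starting material
3 | 2,2-dimethylchroman-6-ol | CC1(C)CCc2cc(O)ccc2O1 | intermediate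
4 | tert-butyl[(2,2-dimethylchroman-6-yl)oxy]dimethylsilane | CC1(C)CCc2cc(O[Si](C)(C)C(C)(C)C)ccc2O1 | intermediate
5 | 8-lithio derivative of 4 | [Li]c1cc(O[Si](C)(C)C(C)(C)C)cc2c1OC(C)(C)CC2 | intermediate
6 | 1-[6-(tert-butyldimethylsilyloxy)-2,2-dimethylchroman-8-yl]ethan-1-one | CC(=O)c1cc(O[Si](C)(C)C(C)(C)C)cc2c1OC(C)(C)CC2 | intermediate
7 | 5-bromo-2,4-dihydroxybenzaldehyde | O=Cc1cc(Br)c(O)cc1O | starting material
8 | 5-bromo-2-hydroxy-4-(triisopropylsilyloxy)benzaldehyde | O=Cc1cc(Br)c(O[Si](C(C)C)(C(C)C)C(C)C)cc1O | intermediate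
9 | (±)-4-bromo-2-(1-hydroxy-3-methylbut-2-en-1-yl)-5-(triisopropylsilyloxy)phenol | CC(C)=CC(O)c1cc(Br)c(O[Si](C(C)C)(C(C)C)C(C)C)cc1O | intermediate
10 | 4-bromo-6-(3-methylbut-2-en-1-ylidene)-3-(triisopropylsilyloxy)cyclohexa-2,4-dien-1-one (o-quinone methide) | CC(C)=CC=C1C=C(Br)C(O[Si](C(C)C)(C(C)C)C(C)C)=CC1=O | intermediate
11 | 6-bromo-2,2-dimethyl-7-(triisopropylsilyloxy)-2H-chromene | CC1(C)C=Cc2cc(Br)c(O[Si](C(C)C)(C(C)C)C(C)C)cc2O1 | intermediate
12 | 1-[6-(TBSO)-2,2-dimethylchroman-8-yl]-2-[2,2-dimethyl-7-(TIPSO)-2H-chromen-6-yl]ethan-1-one | O=C(Cc1cc2C=CC(C)(C)Oc2cc1O[Si](C(C)C)(C(C)C)C(C)C)c1cc(O[Si](C)(C)C(C)(C)C)cc2c1OC(C)(C)CC2 | intermediate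
13 | lithium (Z)-enolate of 12 | [Li]O/C(=C\c1cc2C=CC(C)(C)Oc2cc1O[Si](C(C)C)(C(C)C)C(C)C)c1cc(O[Si](C)(C)C(C)(C)C)cc2c1OC(C)(C)CC2 | intermediate
14 | (Z)-1-[6-(TBSO)-2,2-dimethylchroman-8-yl]-2-[2,2-dimethyl-7-(TIPSO)-2H-chromen-6-yl]-3-hydroxyprop-2-en-1-one (chelated enol of the α-formyl ketone) | O/C=C(/c1cc2C=CC(C)(C)Oc2cc1O[Si](C(C)C)(C(C)C)C(C)C)C(=O)c1cc(O[Si](C)(C)C(C)(C)C)cc2c1OC(C)(C)CC2 | intermediate
15 | (Z)-2-[2,2-dimethyl-7-(TIPSO)-2H-chromen-6-yl]-3-hydroxy-1-(6-hydroxy-2,2-dimethylchroman-8-yl)prop-2-en-1-one | O/C=C(/c1cc2C=CC(C)(C)Oc2cc1O[Si](C(C)C)(C(C)C)C(C)C)C(=O)c1cc(O)cc2c1OC(C)(C)CC2 | intermediate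
16 | (±)-8a-hydroxy-2,2-dimethyl-3,4-dihydro-2H-chromen-6(8aH)-one carrying the 2-aryl-3-hydroxyacryloyl group at C8 (hemiketal) | O/C=C(/c1cc2C=CC(C)(C)Oc2cc1O[Si](C(C)C)(C(C)C)C(C)C)C(=O)C1=CC(=O)C=C2CCC(C)(C)OC12O | intermediate
17 | 2-{(Z)-2-[2,2-dimethyl-7-(TIPSO)-2H-chromen-6-yl]-3-hydroxyacryloyl}-6-(3-hydroxy-3-methylbutyl)-1,4-benzoquinone | O/C=C(/c1cc2C=CC(C)(C)Oc2cc1O[Si](C(C)C)(C(C)C)C(C)C)C(=O)C1=CC(=O)C=C(CCC(C)(C)O)C1=O | intermediate
18 | 3-[2,2-dimethyl-7-(TIPSO)-2H-chromen-6-yl]-6-(3-hydroxy-3-methylbutyl)-4H-chromene-4,5,8-trione (isoflavone-5,8-quinone) | CC(C)(O)CCC1=CC(=O)C2=C(C1=O)C(=O)C(=CO2)c1cc2C=CC(C)(C)Oc2cc1O[Si](C(C)C)(C(C)C)C(C)C | intermediate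
19 | 3-[2,2-dimethyl-7-(TIPSO)-2H-chromen-6-yl]-5,8-dihydroxy-6-(3-hydroxy-3-methylbutyl)-4H-chromen-4-one | CC(C)(O)CCc1cc(O)c2occ(-c3cc4C=CC(C)(C)Oc4cc3O[Si](C(C)C)(C(C)C)C(C)C)c(=O)c2c1O | intermediate
20 | target (achiral) | CC(C)(O)CCc1cc(O)c2occ(-c3cc4c(cc3O)OC(C)(C)C=C4)c(=O)c2c1O | target

**Summary**
Total steps: 10.
Longest linear sequence: 8 (steps 1, 2, 3, 6, 7, 8, 9, 10).

**Steps most likely to fail**

Step 9 (new method).
- What may go wrong: the iodane may attack the enol as well as the phenol. Water or acetate may add to C8a faster than the enol oxygen. The acylquinone may lose its formyl group by hydrolysis. The electron-poor pyranone of 18 may be opened by water before the reduction.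
- Fallback (known chemistry only): O1 is placed on ring A first and ring C is closed in the classical direction, while the chroman ring still masks O5. The fallback sets out from chromanol 3. IBX should oxygenate it at the less hindered ortho position C7 to 2,2-dimethylchroman-6,7-dione F1, which is reduced in the same flask with Na2S2O4 to 2,2-dimethylchroman-6,7-diol F2. MOMCl/i-Pr2NEt would give bis-MOM ether F3. Directed lithiation at C8, which lies between O1 and the 7-OMOM group, followed by N-methoxy-N-methylacetamide would give methyl ketone F4. α-Arylation with bromide 11 as in step 6 would give deoxybenzoin F5. HCl in MeOH would give catechol ketone F6; acid is harmless here because neither the tertiary alcohol nor the hydroquinone exists yet. DMF-DMA would lead through enaminone F7, which can close only through the 7-OH, the single OH ortho to the acyl carbon, to chroman-fused 8-hydroxyisoflavone F8. PhI(OAc)2 in aqueous MeCN would then open this p-alkoxyphenol to isoflavonequinone 18, where the route is rejoined (Na2S2O4 to 19).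

Step 3.
- What may go wrong: metalation may take place next to the silyloxy group (followed by migration of silicon from O to C) or at benzylic C4, or the alkyllithium may attack silicon.
- Fallback: it sets out from silyl ether 4. Iridium-catalysed C–H borylation ([Ir(OMe)(cod)]2, dtbpy, B2pin2, hexane, 60 °C) is governed by steric access and should avoid C5 and C7 beside the OTBS group, giving 8-pinacolboronate F9. Palladium-catalysed acylative Suzuki–Miyaura coupling with acetic anhydride would return to ketone 6.

Step 6.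
- What may go wrong: oxidative addition to the electron-rich bromide beside the bulky OTIPS group may be slow. Protodebromination, loss of a silyl group at 90 °C or a second arylation could then take over.
- Fallback: the C3–C4 bond is made by a 1,2-acyl shift instead of the C3–C1′ bond by coupling. The fallback sets out from bromide 11. Bromine–lithium exchange (n-BuLi) and DMF would give chromene-6-carbaldehyde F10. Aldol addition of the lithium enolate of ketone 6 would give aldol F11, and PPTS in warm toluene would dehydrate this doubly activated benzylic alcohol to (E)-chalcone F12. Weitz–Scheffer epoxidation (t-BuOOH, DBU) attacks only the electron-poor enone and not the chromene alkene, and would give trans-epoxide F13. BF3·OEt2 at low temperature should open the epoxide at the benzylic carbon with 1,2-shift of the aroyl group, the classical entry to α-formyl deoxybenzoins. This gives formyl ketone 14 directly, so that 12 and step 7 are bypassed.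

**Further compounds**
F1 | step 9 | 2,2-dimethylchroman-6,7-dione | CC1(C)CCC2=CC(=O)C(=O)C=C2O1
F2 | step 9 | 2,2-dimethylchroman-6,7-diol | CC1(C)CCc2cc(O)c(O)cc2O1
F3 | step 9 | 6,7-bis(methoxymethoxy)-2,2-dimethylchroman | CC1(C)CCc2cc(OCOC)c(OCOC)cc2O1
F4 | step 9 | 1-[6,7-bis(methoxymethoxy)-2,2-dimethylchroman-8-yl]ethan-1-one | CC(=O)c1c(OCOC)c(OCOC)cc2c1OC(C)(C)CC2
F5 | step 9 | 1-[6,7-bis(methoxymethoxy)-2,2-dimethylchroman-8-yl]-2-[2,2-dimethyl-7-(TIPSO)-2H-chromen-6-yl]ethan-1-one | O=C(Cc1cc2C=CC(C)(C)Oc2cc1O[Si](C(C)C)(C(C)C)C(C)C)c1c(OCOC)c(OCOC)cc2c1OC(C)(C)CC2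
F6 | step 9 | 1-(6,7-dihydroxy-2,2-dimethylchroman-8-yl)-2-[2,2-dimethyl-7-(TIPSO)-2H-chromen-6-yl]ethan-1-one | O=C(Cc1cc2C=CC(C)(C)Oc2cc1O[Si](C(C)C)(C(C)C)C(C)C)c1c(O)c(O)cc2c1OC(C)(C)CC2
F7 | step 9 | (E)-1-(6,7-dihydroxy-2,2-dimethylchroman-8-yl)-3-(dimethylamino)-2-[2,2-dimethyl-7-(TIPSO)-2H-chromen-6-yl]prop-2-en-1-one | CN(C)/C=C(\c1cc2C=CC(C)(C)Oc2cc1O[Si](C(C)C)(C(C)C)C(C)C)C(=O)c1c(O)c(O)cc2c1OC(C)(C)CC2
F8 | step 9 | 8-hydroxyisoflavone with a 2,2-dimethyldihydropyran ring fused through O5 and C6, 2′-O-TIPS | CC1(C)CCc2cc(O)c3occ(-c4cc5C=CC(C)(C)Oc5cc4O[Si](C(C)C)(C(C)C)C(C)C)c(=O)c3c2O1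
F9 | step 3 | tert-butyl{[2,2-dimethyl-8-(4,4,5,5-tetramethyl-1,3,2-dioxaborolan-2-yl)chroman-6-yl]oxy}dimethylsilane | CC1(C)CCc2cc(O[Si](C)(C)C(C)(C)C)cc(B3OC(C)(C)C(C)(C)O3)c2O1
F10 | step 6 | 2,2-dimethyl-7-(triisopropylsilyloxy)-2H-chromene-6-carbaldehyde | O=Cc1cc2C=CC(C)(C)Oc2cc1O[Si](C(C)C)(C(C)C)C(C)C
F11 | step 6 | (±)-1-[6-(TBSO)-2,2-dimethylchroman-8-yl]-3-[2,2-dimethyl-7-(TIPSO)-2H-chromen-6-yl]-3-hydroxypropan-1-one | OC(CC(=O)c1cc(O[Si](C)(C)C(C)(C)C)cc2c1OC(C)(C)CC2)c1cc2C=CC(C)(C)Oc2cc1O[Si](C(C)C)(C(C)C)C(C)C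
F12 | step 6 | (E)-1-[6-(TBSO)-2,2-dimethylchroman-8-yl]-3-[2,2-dimethyl-7-(TIPSO)-2H-chromen-6-yl]prop-2-en-1-one | O=C(/C=C/c1cc2C=CC(C)(C)Oc2cc1O[Si](C(C)C)(C(C)C)C(C)C)c1cc(O[Si](C)(C)C(C)(C)C)cc2c1OC(C)(C)CC2
F13 | step 6 | (±)-trans-epoxide of F12 (one enantiomer drawn) | O=C([C@@H]1O[C@H]1c1cc2C=CC(C)(C)Oc2cc1O[Si](C(C)C)(C(C)C)C(C)C)c1cc(O[Si](C)(C)C(C)(C)C)cc2c1OC(C)(C)CC2
A1 | direct plan | 5-hydroxy-6-(3-hydroxy-3-methylbutyl)-3-iodo-8-(methoxymethoxy)-4H-chromen-4-one | O=c1c(I)coc2c(OCOC)cc(CCC(C)(C)O)c(O)c12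
A2 | direct plan | 2-[7-(methoxymethoxy)-2,2-dimethyl-2H-chromen-6-yl]-4,4,5,5-tetramethyl-1,3,2-dioxaborolane | CC1(C)C=Cc2cc(B3OC(C)(C)C(C)(C)O3)c(OCOC)cc2O1
A3 | direct plan | 8,2′-bis-O-MOM ether of the target | CC(C)(O)CCc1cc(OCOC)c2occ(-c3cc4c(cc3OCOC)OC(C)(C)C=C4)c(=O)c2c1O
A4 | direct plan | 1,2,4-tris(methoxymethoxy)benzene | COCOc1ccc(OCOC)c(OCOC)c1
A5 | direct plan | (E)-3-(dimethylamino)-1-[2,6-dihydroxy-3-(3-hydroxy-3-methylbutyl)-5-(methoxymethoxy)phenyl]prop-2-en-1-one | CN(C)/C=C/C(=O)c1c(O)c(OCOC)cc(CCC(C)(C)O)c1O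
A6 | direct plan | 2-bromo-5-[(2-methylbut-3-yn-2-yl)oxy]phenol | C#CC(C)(C)Oc1ccc(Br)c(O)c1
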